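Remark on the chemistry: positions are named in isoflavone numbering (O1, C2, C3, C4, C4a, C5 to C8, C8a; ring B primed), also where ring C is not yet closed. Compounds 1, 5, 8 and 13 are taken as purchasable, and the C2 acetal of alternative 1 is taken as the dimethyl acetal. The key-step precursor and product were checked atom by atom against the target and no structural correction was needed.

## Structural features

Isoirigenin is an isoflavone: benzo ring A is fused to the 4-pyranone ring C through C4a and C8a, and aryl ring B is attached to C3 by a single bond. There is no stereocentre, so every problem is one of regiochemistry and oxygen differentiation. Ring A has a single hydrogen (C6); C5 bears a hydroxyl hydrogen-bonded to the C4 carbonyl, C7 a free hydroxyl, C8 a methoxy group and C8a the ring oxygen. Ring B bears a free 3'-hydroxyl beside two methoxy groups. The three phenols make the target and its late precursors oxidation-prone, the pyranone opens in strong base, the C2-C3 double bond can be over-reduced, and strong acid can open ring C and reclose it through the C5 oxygen to the 6-methoxy isomer. The real difficulty is to place four oxygens on ring A in four different states without passing through an ambiguous polyphenol. The key step uses two facts: the C5 hydroxyl is para to the C8 methoxy, and C8a, C8 and C7 bear three adjacent oxygens. These map onto a ketene carbonyl (C5), a capped squarate carbinol (C8), a squarate ester oxygen (C8a) and a vinyl ether oxygen (C7), with C6 as the vinyl CH2 and C4a carrying the masked C4 carbonyl.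

## Logic of the disconnections

**25 to 24.** The two benzylic C-O bonds (C5 and C3') are cut last. Both phenols are then released by one neutral hydrogenolysis, which avoids the acid that could isomerise the 8-methoxy skeleton. The forward step must spare the C2-C3 double bond and needs sulfur-free material.

**24 to 22.** The O1-C2 and C2-C3 bonds are cut and C2 is removed as a one-carbon unit at the formic acid level (from DMF). Ring C and its double bond disappear and a deoxybenzoin remains. The forward step demands that, of the two oxygens ortho to the ketone, only the C8a oxygen is free; the C5 oxygen is therefore a benzyl ether in 22.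

**22 to 21 to 20.** The C8a and C7 hydroxyls are returned to tert-butyl ethers and the C4 carbonyl to a dithiane. The forward order is thioacetal hydrolysis first, on the fully capped and oxidation-resistant 20, then acidolysis of 21. The hydrolysis must be non-oxidative and buffered.

**20 to 19.** The C5 O-benzyl bond is cut. The forward alkylation must be done before the ketone exists, so that the acidic deoxybenzoin CH2 cannot be C-benzylated.

**19 to 16 (key).** The C5-C6 bond is cut (retro 6π closure), then the C5-C8 bond of a cyclobutenone is re-formed (retro 4π opening). A pentasubstituted, fully differentiated benzene ring becomes a four-membered ring whose substituents already encode every oxygen. The forward step demands outward rotation of the C4 methoxy group and conditions that spare the tert-butyl ethers.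

**16 to 12 and 13.** The bond between the future C8 and C7 is cut, together with the O-methyl bond. The forward step demands α-metalation of 13, addition to the ketone-like carbonyl of 12 and not to the vinylogous ester carbonyl, and O-methylation of the alkoxide in the presence of thioacetal sulfur.

**12 to 7 and 8.** The C4-C4a bond is cut. An acyl anion equivalent adds to one carbonyl of the symmetrical 8, so no regiochemical question arises. The forward step demands a clean addition of a tertiary carbanion and the acylative rearrangement of the adduct to the dione.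

**7 to 4 and 5.** The C3-C4 bond is cut by a dithiane alkylation; the demand is a reactive benzylic halide.

**4 to 3 to 2 to 1.** Functional group changes only: bromide from alcohol, alcohol from aldehyde, benzyl ether from the phenol of 1. Ring B's oxygen pattern is bought, not made.

## Other disconnections considered

**Alternative 1:** The cut is the O1-C8a bond, made last, with ring A at the quinone oxidation level.

- **Forward key step.** Racemic acylhydroquinone A2 would be oxidised at a carbon anode at low potential to acylquinone A3. Acid would free the C2 aldehyde, whose enol oxygen would add 6-endo (oxa-Michael) to the quinone carbon next to the acyl group. Tautomerisation would give the 5,8-diol A1.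
- **In favour.** The attacked carbon is doubly activated and the only one within reach, so closure needs no blocking group on the C5 oxygen; on regiocontrol of ring closure it is the equal of the chosen plan. It needs no organolithium, no sulfur and no cryogenic step, and the oxidant is the electrode; on these points it is better.
- **Against.** A1 must still be methylated on the C8 hydroxyl alone, which is plausible because the C5 hydroxyl is chelated but is an extra selective step. Two isopropyl ethers must then be cleaved with a Lewis acid such as BCl3 beside three methyl ethers, one of them flanked by a chelating oxygen; the same acid invites the ring-opening isomerisation. A3 is a very reactive acylquinone (hydration, dimerisation). The ring A pattern of A2 rests on a regioselective aromatic acylation, not on construction.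
- **Comparison.** Mechanistically it is a polar addition to a quinone against a pericyclic cascade. The step count should be about the same. The chosen plan ends with a neutral hydrogenolysis and not with a Lewis-acid dealkylation.

**Alternative 2:** The cut takes the C3-C1' and O1-C2 bonds in one operation.

- **Forward key step.** Enaminone A5, one condensation away from 2-hydroxyacetophenone A7, would be coupled with boronate A6 using Pd(OAc)2 (divalent palladium) and Cu(OAc)2 (divalent copper) as terminal oxidant. The sequence is palladation of the nucleophilic α-carbon, transmetalation from boron, reductive elimination and reoxidation of zerovalent palladium. The phenol then displaces dimethylamine by addition-elimination to give A4, one hydrogenolysis from the target.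
- **In favour.** It is the most convergent of the four and clearly better on step economy after the fragments. Its endgame equals that of the chosen plan.
- **Against.** A7 must already carry the single free hydroxyl next to the methoxy group and two benzyl ethers. The 6-methoxy against 8-methoxy problem is thus moved into the preparation of A7 from a phloroglucinol-type ketone (nuclear oxidation, selective alkylations) and not solved. The electron-rich boronate A6 may homocouple or protodeboronate under oxidative conditions, and A5 can cyclise without arylation.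
- **Comparison.** The chosen plan is longer, linear and uses stoichiometric organolithiums, but it builds the oxygen pattern and does not presuppose it. If A7 were readily available, alternative 2 would be the better route.

**Alternative 3:** The cut is the C3-C4 bond, with ring C closed as a carbinol.

- **Forward key step.** Keto aldehyde A9, from O-alkylation of salicylaldehyde A10 with phenacyl bromide A11, would be treated with a triazolium salt and base. The carbene converts the aldehyde into an acyl anion equivalent that adds to the tethered ketone (intramolecular crossed benzoin) to give racemic A8. Dehydration across C2-C3 would give A4, then hydrogenolysis.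
- **In favour.** It is metal-free, catalytic and mild, with a simple ether-forming assembly; on reagent economy it is better than the chosen plan.
- **Against.** A stereocentre is made only to be destroyed, and dehydrating a tertiary α-ketol costs an extra step with a risk of α-ketol rearrangement. The aldehyde of A9 is flanked by two ortho oxygens and deactivated by donors. The base can trigger intramolecular aldol of the acidic O-CH2-CO group onto the aldehyde, leading to a 2-aroylbenzofuran (Rap-Stoermer pathway). A10 carries the same presupposed ring A pattern as A7.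
- **Comparison.** Overall length should be similar once A10 is counted. The chosen plan uses heavier reagents but forms no redundant stereocentre and fixes the regiochemistry by construction.

Key step: step 7

## Route

Step 1
Reactants: 1 3-hydroxy-4,5-dimethoxybenzaldehyde
Product: 2 3-(benzyloxy)-4,5-dimethoxybenzaldehyde
Conditions: BnBr, K2CO3, DMF, rt
Reagents that add atoms: benzyl bromide, BrCc1ccccc1
Why: Williamson ether synthesis on the only phenol; the benzyl ether should survive organolithiums, trifluoroacetic acid and BF3·OEt2 and leaves in the final hydrogenolysis together with the C5 benzyl ether.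

Step 2
Reactants: 2 3-(benzyloxy)-4,5-dimethoxybenzaldehyde
Product: 3 [3-(benzyloxy)-4,5-dimethoxyphenyl]methanol
Conditions: NaBH4, MeOH/THF, 0 °C
Reagents that add atoms: none
Why: Hydride reduction of an aromatic aldehyde; no other reducible group is present.

Step 3
Reactants: 3 [3-(benzyloxy)-4,5-dimethoxyphenyl]methanol
Product: 4 1-(benzyloxy)-5-(bromomethyl)-2,3-dimethoxybenzene
Conditions: PBr3, CH2Cl2, 0 °C
Reagents that add atoms: phosphorus tribromide, BrP(Br)Br
Why: Conversion of a benzylic alcohol into the bromide through its phosphite ester; the bromide is used without long storage because it is an activated benzylic halide.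

Step 4
Reactants: 4 1-(benzyloxy)-5-(bromomethyl)-2,3-dimethoxybenzene; 5 1,3-dithiane
Product: 7 2-[3-(benzyloxy)-4,5-dimethoxybenzyl]-1,3-dithiane, via 2-lithio-1,3-dithiane 6 (not isolated)
Conditions: 5, n-BuLi, THF, −30 °C; then 4, −78 to 0 °C
Reagents that add atoms: none
Why: Corey-Seebach alkylation: the sulfur-stabilised carbanion 6 displaces the reactive benzylic bromide by SN2 and forms the future C3-C4 bond.

Step 5
Reactants: 7 2-[3-(benzyloxy)-4,5-dimethoxybenzyl]-1,3-dithiane; 8 di-tert-butyl squarate
Product: 12 3-tert-butoxy-4-{2-[3-(benzyloxy)-4,5-dimethoxybenzyl]-1,3-dithian-2-yl}cyclobut-3-ene-1,2-dione, via lithiated dithiane 9 (not isolated), via lithium alkoxide adduct 10 (not isolated), via trifluoroacetate ester 11 (not isolated)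
Conditions: 7, n-BuLi, THF, −30 °C; add to 8, THF, −78 °C; then (CF3CO)2O, −78 to 0 °C; aq. NaHCO3
Reagents that add atoms: none
Why: A second Corey-Seebach metalation gives the tertiary carbanion 9, which adds 1,2 to a carbonyl of the symmetrical squarate (a 1,4-addition with loss of tert-butoxide would end in the same dione), forming the future C4-C4a bond. Trifluoroacetylation of alkoxide 10 makes the carbinol oxygen a leaving group; ionisation of 11, assisted by the neighbouring tert-butoxy oxygen, and loss of that tert-butyl group give the cyclobutenedione, the standard squarate to cyclobutenedione sequence. Inverse addition at −78 °C should prevent double addition, and the product has no acidic hydrogen next to the ring.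

Step 6
Reactants: 12 3-tert-butoxy-4-{2-[3-(benzyloxy)-4,5-dimethoxybenzyl]-1,3-dithian-2-yl}cyclobut-3-ene-1,2-dione; 13 tert-butyl vinyl ether
Product: 16 racemic 3-tert-butoxy-4-(1-tert-butoxyethenyl)-2-{2-[3-(benzyloxy)-4,5-dimethoxybenzyl]-1,3-dithian-2-yl}-4-methoxycyclobut-2-en-1-one, via 1-tert-butoxyvinyllithium 14 (not isolated), via lithium alkoxide 15 (not isolated)
Conditions: 13 (excess), t-BuLi, THF, −78 to 0 °C; then 12, −78 °C; then MeOTf, −78 to −40 °C; Et3N, aq. NaHCO3
Reagents that add atoms: methyl trifluoromethanesulfonate, COS(=O)(=O)C(F)(F)F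
Why: Oxygen-directed α-lithiation of a vinyl ether gives 14, which adds 1,2 to the more electrophilic, ketone-like carbonyl of 12 (the one next to the tert-butoxy-bearing carbon); the other carbonyl is a vinylogous ester and is shielded by the quaternary dithianyl carbon. The new quaternary carbon forms as a racemate and is erased in step 7. The hard tertiary alkoxide 15 should be O-methylated by methyl triflate at low temperature faster than the thioacetal sulfur, provided the reagent only slightly exceeds total base and is destroyed with Et3N before warming.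

Step 7
Reactants: 16 racemic 3-tert-butoxy-4-(1-tert-butoxyethenyl)-2-{2-[3-(benzyloxy)-4,5-dimethoxybenzyl]-1,3-dithian-2-yl}-4-methoxycyclobut-2-en-1-one
Product: 19 3,5-di-tert-butoxy-2-{2-[3-(benzyloxy)-4,5-dimethoxybenzyl]-1,3-dithian-2-yl}-4-methoxyphenol, via dienylketene 17 (not isolated), via cyclohexadienone 18 (not isolated)
Conditions: PhMe (degassed, base-washed glassware), 110 °C, argon
Reagents that add atoms: none
Why: Heating triggers the thermal conrotatory 4π electrocyclic opening of the C1-C4 bond of the cyclobutenone; the C4 methoxy group, the better donor, rotates outward and the 1-tert-butoxyvinyl group inward, so that the (Z)-dienylketene 17 has its ketene carbon (future C5) next to the vinyl CH2 (future C6). A thermal disrotatory 6π electrocyclisation then forms the C5-C6 bond and closes ring A as the six-membered carbocycle of cyclohexa-2,4-dienone 18, and a proton shift from C6 to oxygen gives phenol 19, with aromatisation as the driving force. The closest known reaction type is the thermal ring expansion of squarate-derived 4-alkenyl-4-alkoxycyclobutenones to highly oxygenated phenols (Moore rearrangement), a relative of the Danheiser benzannulation. No stereocentre is formed and the racemic C4 centre of 16 is erased. The only selectivity needed is torquoselectivity, secured by the donor methoxy group on C4; the connectivity of 16 already fixes that the ketene carbonyl becomes the C5 hydroxyl, the capped carbinol the C8 methoxy, the squarate oxygen the C8a oxygen and the vinyl ether oxygen the C7 oxygen, with the dithiane on C4a. A ketene formed with the vinyl group outward cannot cyclise and should reclose to 16, so both rotation modes funnel to 19. The moderate temperature and acid-free glassware are chosen to keep the tert-butyl enol ether and aryl ethers from losing isobutene, and exclusion of water and air protects the ketene and the electron-rich phenol.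

Step 8
Reactants: 19 3,5-di-tert-butoxy-2-{2-[3-(benzyloxy)-4,5-dimethoxybenzyl]-1,3-dithian-2-yl}-4-methoxyphenol
Product: 20 2-[6-(benzyloxy)-2,4-di-tert-butoxy-3-methoxyphenyl]-2-[3-(benzyloxy)-4,5-dimethoxybenzyl]-1,3-dithiane
Conditions: BnBr, Cs2CO3, DMF, rt, argon
Reagents that add atoms: benzyl bromide, BrCc1ccccc1
Why: Williamson etherification of the only free phenol; the phenoxide is far more nucleophilic than thioacetal sulfur. Capping the C5 oxygen here, before a ketone with an acidic CH2 exists, is what later forces ring C to close through the C8a oxygen.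

Step 9
Reactants: 20 2-[6-(benzyloxy)-2,4-di-tert-butoxy-3-methoxyphenyl]-2-[3-(benzyloxy)-4,5-dimethoxybenzyl]-1,3-dithiane
Product: 21 1-[6-(benzyloxy)-2,4-di-tert-butoxy-3-methoxyphenyl]-2-[3-(benzyloxy)-4,5-dimethoxyphenyl]ethan-1-one
Conditions: MeI, NaHCO3, aq. MeCN, 40 °C
Reagents that add atoms: water, O
Why: Alkylative thioacetal hydrolysis (S-methylation, opening to the thionium ion, capture by water); no oxidant is involved, so the fully O-capped electron-rich rings should be untouched, and the bicarbonate buffer protects the tert-butyl ethers.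

Step 10
Reactants: 21 1-[6-(benzyloxy)-2,4-di-tert-butoxy-3-methoxyphenyl]-2-[3-(benzyloxy)-4,5-dimethoxyphenyl]ethan-1-one
Product: 22 1-[6-(benzyloxy)-2,4-dihydroxy-3-methoxyphenyl]-2-[3-(benzyloxy)-4,5-dimethoxyphenyl]ethan-1-one
Conditions: CF3CO2H, CH2Cl2, 0 °C
Reagents that add atoms: none
Why: Acidolysis of aryl tert-butyl ethers (E1 loss of isobutene) is fast at 0 °C, while aryl benzyl ethers, methyl ethers and the ketone are stable for the short time needed; the hydroxyls set free are those of C8a and C7, now on a ring deactivated by the acyl group.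

Step 11
Reactants: 22 1-[6-(benzyloxy)-2,4-dihydroxy-3-methoxyphenyl]-2-[3-(benzyloxy)-4,5-dimethoxyphenyl]ethan-1-one
Product: 24 5-(benzyloxy)-3-[3-(benzyloxy)-4,5-dimethoxyphenyl]-7-hydroxy-8-methoxy-4H-chromen-4-one, via enaminone 23 (not isolated)
Conditions: BF3·OEt2, DMF, rt; then MsCl, 60 °C; aq. NaOAc
Reagents that add atoms: N,N-dimethylformamide, CN(C)C=O
Why: Deoxybenzoin route to isoflavones: BF3 chelates the 2-hydroxyketone and promotes enolisation, the iminium reagent from DMF and MsCl formylates the activated CH2 to give enaminone 23, and the only free ortho oxygen (C8a) displaces dimethylamine by addition-elimination to close ring C. The C5 benzyl ether excludes closure through the other ortho oxygen and hence the 6-methoxy isomer; the free C7 hydroxyl is tolerated by this procedure.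

Step 12
Reactants: 24 5-(benzyloxy)-3-[3-(benzyloxy)-4,5-dimethoxyphenyl]-7-hydroxy-8-methoxy-4H-chromen-4-one
Product: 25 isoirigenin, 5,7-dihydroxy-3-(3-hydroxy-4,5-dimethoxyphenyl)-8-methoxy-4H-chromen-4-one
Conditions: H2 (1 atm), Pd/C (palladium on carbon), EtOAc/MeOH, rt
Reagents that add atoms: none
Why: Hydrogenolysis of both aryl benzyl ethers under neutral conditions, stopped after uptake of two equivalents, should leave the chromone double bond and the methyl ethers intact and avoids acid that could isomerise the 8-methoxy skeleton.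

## Compound list

1 | 3-hydroxy-4,5-dimethoxybenzaldehyde | COc1cc(C=O)cc(O)c1OC | starting material
2 | 3-(benzyloxy)-4,5-dimethoxybenzaldehyde | COc1cc(C=O)cc(OCc2ccccc2)c1OC | intermediate
3 | [3-(benzyloxy)-4,5-dimethoxyphenyl]methanol | COc1cc(CO)cc(OCc2ccccc2)c1OC | intermediate
4 | 1-(benzyloxy)-5-(bromomethyl)-2,3-dimethoxybenzene | COc1cc(CBr)cc(OCc2ccccc2)c1OC | intermediate
5 | 1,3-dithiane | C1CSCSC1 | starting material
6 | 2-lithio-1,3-dithiane (not isolated) | [Li]C1SCCCS1 | intermediate
7 | 2-[3-(benzyloxy)-4,5-dimethoxybenzyl]-1,3-dithiane | COc1cc(CC2SCCCS2)cc(OCc2ccccc2)c1OC | intermediate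
8 | di-tert-butyl squarate, 3,4-di-tert-butoxycyclobut-3-ene-1,2-dione | CC(C)(C)OC1=C(OC(C)(C)C)C(=O)C1=O | starting material
9 | 2-[3-(benzyloxy)-4,5-dimethoxybenzyl]-2-lithio-1,3-dithiane (not isolated) | [Li]C1(Cc2cc(OC)c(OC)c(OCc3ccccc3)c2)SCCCS1 | intermediate
10 | lithium 1-{2-[3-(benzyloxy)-4,5-dimethoxybenzyl]-1,3-dithian-2-yl}-2,3-di-tert-butoxy-4-oxocyclobut-2-en-1-olate, racemic (not isolated) | [Li+].[O-]C1(C2(Cc3cc(OC)c(OC)c(OCc4ccccc4)c3)SCCCS2)C(OC(C)(C)C)=C(OC(C)(C)C)C1=O | intermediate
11 | 1-{2-[3-(benzyloxy)-4,5-dimethoxybenzyl]-1,3-dithian-2-yl}-2,3-di-tert-butoxy-4-oxocyclobut-2-en-1-yl trifluoroacetate, racemic (not isolated) | CC(C)(C)OC1=C(OC(C)(C)C)C(OC(=O)C(F)(F)F)(C2(Cc3cc(OC)c(OC)c(OCc4ccccc4)c3)SCCCS2)C1=O | intermediate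
12 | 3-tert-butoxy-4-{2-[3-(benzyloxy)-4,5-dimethoxybenzyl]-1,3-dithian-2-yl}cyclobut-3-ene-1,2-dione | CC(C)(C)OC1=C(C2(Cc3cc(OC)c(OC)c(OCc4ccccc4)c3)SCCCS2)C(=O)C1=O | intermediate
13 | tert-butyl vinyl ether | C=COC(C)(C)C | starting material
14 | 1-tert-butoxyvinyllithium (not isolated) | [Li]C(=C)OC(C)(C)C | intermediate
15 | lithium 2-tert-butoxy-1-(1-tert-butoxyethenyl)-3-{2-[3-(benzyloxy)-4,5-dimethoxybenzyl]-1,3-dithian-2-yl}-4-oxocyclobut-2-en-1-olate, racemic (not isolated) | [Li+].[O-]C1(C(=C)OC(C)(C)C)C(OC(C)(C)C)=C(C2(Cc3cc(OC)c(OC)c(OCc4ccccc4)c3)SCCCS2)C1=O | intermediate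
16 | racemic 3-tert-butoxy-4-(1-tert-butoxyethenyl)-2-{2-[3-(benzyloxy)-4,5-dimethoxybenzyl]-1,3-dithian-2-yl}-4-methoxycyclobut-2-en-1-one | COC1(C(=C)OC(C)(C)C)C(OC(C)(C)C)=C(C2(Cc3cc(OC)c(OC)c(OCc4ccccc4)c3)SCCCS2)C1=O | intermediate
17 | (3Z)-3,5-di-tert-butoxy-2-{2-[3-(benzyloxy)-4,5-dimethoxybenzyl]-1,3-dithian-2-yl}-4-methoxyhexa-1,3,5-trien-1-one (not isolated) | O=C=C(C1(Cc2cc(OC)c(OC)c(OCc3ccccc3)c2)SCCCS1)/C(OC(C)(C)C)=C(OC)\C(=C)OC(C)(C)C | intermediate
18 | 3,5-di-tert-butoxy-2-{2-[3-(benzyloxy)-4,5-dimethoxybenzyl]-1,3-dithian-2-yl}-4-methoxycyclohexa-2,4-dien-1-one (not isolated) | O=C1CC(OC(C)(C)C)=C(OC)C(OC(C)(C)C)=C1C1(Cc2cc(OC)c(OC)c(OCc3ccccc3)c2)SCCCS1 | intermediate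
19 | 3,5-di-tert-butoxy-2-{2-[3-(benzyloxy)-4,5-dimethoxybenzyl]-1,3-dithian-2-yl}-4-methoxyphenol | COc1c(OC(C)(C)C)cc(O)c(C2(Cc3cc(OC)c(OC)c(OCc4ccccc4)c3)SCCCS2)c1OC(C)(C)C | intermediate
20 | 2-[6-(benzyloxy)-2,4-di-tert-butoxy-3-methoxyphenyl]-2-[3-(benzyloxy)-4,5-dimethoxybenzyl]-1,3-dithiane | COc1c(OC(C)(C)C)cc(OCc2ccccc2)c(C2(Cc3cc(OC)c(OC)c(OCc4ccccc4)c3)SCCCS2)c1OC(C)(C)C | intermediate
21 | 1-[6-(benzyloxy)-2,4-di-tert-butoxy-3-methoxyphenyl]-2-[3-(benzyloxy)-4,5-dimethoxyphenyl]ethan-1-one | COc1c(OC(C)(C)C)cc(OCc2ccccc2)c(C(=O)Cc2cc(OC)c(OC)c(OCc3ccccc3)c2)c1OC(C)(C)C | intermediate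
22 | 1-[6-(benzyloxy)-2,4-dihydroxy-3-methoxyphenyl]-2-[3-(benzyloxy)-4,5-dimethoxyphenyl]ethan-1-one | COc1c(O)cc(OCc2ccccc2)c(C(=O)Cc2cc(OC)c(OC)c(OCc3ccccc3)c2)c1O | intermediate
23 | 1-[6-(benzyloxy)-2,4-dihydroxy-3-methoxyphenyl]-2-[3-(benzyloxy)-4,5-dimethoxyphenyl]-3-(dimethylamino)prop-2-en-1-one, alkene geometry not defined (not isolated) | CN(C)C=C(c1cc(OC)c(OC)c(OCc2ccccc2)c1)C(=O)c1c(O)c(OC)c(O)cc1OCc1ccccc1 | intermediate
24 | 5-(benzyloxy)-3-[3-(benzyloxy)-4,5-dimethoxyphenyl]-7-hydroxy-8-methoxy-4H-chromen-4-one | COc1cc(-c2coc3c(OC)c(O)cc(OCc4ccccc4)c3c2=O)cc(OCc2ccccc2)c1OC | intermediate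
25 | isoirigenin, 5,7-dihydroxy-3-(3-hydroxy-4,5-dimethoxyphenyl)-8-methoxy-4H-chromen-4-one | COc1cc(-c2coc3c(OC)c(O)cc(O)c3c2=O)cc(O)c1OC | target

## Step count and least certain steps

Total: 12 steps. Longest linear sequence: 12 steps (1 to 25); 5, 8 and 13 enter as purchased reagents.

**Step 7 (key step).** The most likely failure is steric retardation of the 6π closure by the quaternary dithianyl carbon next to the ketene carbon. The ketene would then be diverted (capture by traces of water, dimerisation), or longer heating would be needed and the tert-butyl enol ether would lose isobutene. The fallback sets out from 5 and 8 and returns at 20; it moves the C3-C4 bond formation behind the ring expansion, so that the ketene carries only a secondary dithianyl group. 6, made from 5 as in step 4, is added to 8 and the adduct treated with (CF3CO)2O as in step 5, which should give 3-tert-butoxy-4-(1,3-dithian-2-yl)cyclobut-3-ene-1,2-dione F1. Addition of 14 at −78 °C and capping with methyl triflate should give racemic 3-tert-butoxy-4-(1-tert-butoxyethenyl)-2-(1,3-dithian-2-yl)-4-methoxycyclobut-2-en-1-one F2. Thermolysis in toluene should give 3,5-di-tert-butoxy-2-(1,3-dithian-2-yl)-4-methoxyphenol F3, and benzylation (BnBr, Cs2CO3, DMF) 2-[6-(benzyloxy)-2,4-di-tert-butoxy-3-methoxyphenyl]-1,3-dithiane F4. Corey-Seebach metalation of F4 (n-BuLi, THF, −30 °C) and alkylation with 4 then gives 20.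

**Step 6.** The most likely failure is incomplete α-metalation of 13, because the tert-butyl group hampers precoordination of the base to the ether oxygen; unreacted t-BuLi would then attack 12. A second risk is S-methylation of the thioacetal by excess methyl triflate; a third is hydrolysis of the tert-butyl enol ether of 16 on acidic silica (base-treated silica should be used). The fallback sets out from 12 and returns at 22; it replaces the nucleophile by one whose acetal oxygen offers a second coordination site and whose enol ether is more robust.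

- Methoxymethyl vinyl ether is metalated with sec-BuLi (THF, −78 °C) to [1-(methoxymethoxy)ethenyl]lithium F5.
- Addition to 12 and capping with methyl triflate should give racemic 3-tert-butoxy-2-{2-[3-(benzyloxy)-4,5-dimethoxybenzyl]-1,3-dithian-2-yl}-4-methoxy-4-[1-(methoxymethoxy)ethenyl]cyclobut-2-en-1-one F6.
- Thermolysis as in step 7 should give 3-tert-butoxy-2-{2-[3-(benzyloxy)-4,5-dimethoxybenzyl]-1,3-dithian-2-yl}-4-methoxy-5-(methoxymethoxy)phenol F7.
- Benzylation as in step 8 gives 2-[6-(benzyloxy)-2-tert-butoxy-3-methoxy-4-(methoxymethoxy)phenyl]-2-[3-(benzyloxy)-4,5-dimethoxybenzyl]-1,3-dithiane F8.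
- Hydrolysis as in step 9 gives 1-[6-(benzyloxy)-2-tert-butoxy-3-methoxy-4-(methoxymethoxy)phenyl]-2-[3-(benzyloxy)-4,5-dimethoxyphenyl]ethan-1-one F9.
- HCl in MeOH removes the tert-butyl and the methoxymethyl group together and gives 22.

The same series also answers a loss of isobutene from the enol ether in step 7.

**Step 9.** The most likely failure is stalling after the first S-methylation, or deprotonation of the thionium ion at the benzylic CH2 to a vinyl sulfide that hydrolyses slowly; the thioacetal carbon sits between a di-ortho-substituted aryl group and a benzyl group. The fallback sets out from 20 and returns at 22, bypassing 21. One equivalent of mCPBA (CH2Cl2, −78 °C) or NaIO4 should give the monosulfoxide 2-[6-(benzyloxy)-2,4-di-tert-butoxy-3-methoxyphenyl]-2-[3-(benzyloxy)-4,5-dimethoxybenzyl]-1,3-dithiane 1-oxide F10 as a mixture of diastereomers. Aqueous trifluoroacetic acid then hydrolyses the activated thioacetal S-oxide and cleaves both tert-butyl ethers in the same flask.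

**Step 11.** The most likely failure is loss of the C5 benzyl ether under BF3·OEt2 before ring closure; it lies peri to the chelated carbonyl, and its loss would allow closure through the C5 oxygen and erode the regiochemistry. Electrophilic formylation of C6 on the activated ring is a second risk. The fallback sets out from 22 and returns at 24; it replaces the Lewis-acid procedure by a base-mediated Claisen formylation. Ethyl formate and NaH (THF, 0 °C to rt) formylate the benzylic CH2, and the formyl ketone closes to the hemiacetal 5-(benzyloxy)-3-[3-(benzyloxy)-4,5-dimethoxyphenyl]-2,7-dihydroxy-8-methoxy-2,3-dihydro-4H-chromen-4-one F11 (racemic mixture of diastereomers). Dehydration with catalytic p-TsOH in toluene then gives 24; benzyl ethers are safe throughout.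

## Further compounds

F1 | step 7 | 3-tert-butoxy-4-(1,3-dithian-2-yl)cyclobut-3-ene-1,2-dione | CC(C)(C)OC1=C(C2SCCCS2)C(=O)C1=O
F2 | step 7 | racemic 3-tert-butoxy-4-(1-tert-butoxyethenyl)-2-(1,3-dithian-2-yl)-4-methoxycyclobut-2-en-1-one | COC1(C(=C)OC(C)(C)C)C(OC(C)(C)C)=C(C2SCCCS2)C1=O
F3 | step 7 | 3,5-di-tert-butoxy-2-(1,3-dithian-2-yl)-4-methoxyphenol | COc1c(OC(C)(C)C)cc(O)c(C2SCCCS2)c1OC(C)(C)C
F4 | step 7 | 2-[6-(benzyloxy)-2,4-di-tert-butoxy-3-methoxyphenyl]-1,3-dithiane | COc1c(OC(C)(C)C)cc(OCc2ccccc2)c(C2SCCCS2)c1OC(C)(C)C
F5 | step 6 | [1-(methoxymethoxy)ethenyl]lithium | [Li]C(=C)OCOC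
F6 | step 6 | racemic 3-tert-butoxy-2-{2-[3-(benzyloxy)-4,5-dimethoxybenzyl]-1,3-dithian-2-yl}-4-methoxy-4-[1-(methoxymethoxy)ethenyl]cyclobut-2-en-1-one | COCOC(=C)C1(OC)C(OC(C)(C)C)=C(C2(Cc3cc(OC)c(OC)c(OCc4ccccc4)c3)SCCCS2)C1=O
F7 | step 6 | 3-tert-butoxy-2-{2-[3-(benzyloxy)-4,5-dimethoxybenzyl]-1,3-dithian-2-yl}-4-methoxy-5-(methoxymethoxy)phenol | COCOc1cc(O)c(C2(Cc3cc(OC)c(OC)c(OCc4ccccc4)c3)SCCCS2)c(OC(C)(C)C)c1OC
F8 | step 6 | 2-[6-(benzyloxy)-2-tert-butoxy-3-methoxy-4-(methoxymethoxy)phenyl]-2-[3-(benzyloxy)-4,5-dimethoxybenzyl]-1,3-dithiane | COCOc1cc(OCc2ccccc2)c(C2(Cc3cc(OC)c(OC)c(OCc4ccccc4)c3)SCCCS2)c(OC(C)(C)C)c1OC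
F9 | step 6 | 1-[6-(benzyloxy)-2-tert-butoxy-3-methoxy-4-(methoxymethoxy)phenyl]-2-[3-(benzyloxy)-4,5-dimethoxyphenyl]ethan-1-one | COCOc1cc(OCc2ccccc2)c(C(=O)Cc2cc(OC)c(OC)c(OCc3ccccc3)c2)c(OC(C)(C)C)c1OC
F10 | step 9 | 2-[6-(benzyloxy)-2,4-di-tert-butoxy-3-methoxyphenyl]-2-[3-(benzyloxy)-4,5-dimethoxybenzyl]-1,3-dithiane 1-oxide, mixture of diastereomers | COc1c(OC(C)(C)C)cc(OCc2ccccc2)c(C2(Cc3cc(OC)c(OC)c(OCc4ccccc4)c3)SCCCS2=O)c1OC(C)(C)C
F11 | step 11 | 5-(benzyloxy)-3-[3-(benzyloxy)-4,5-dimethoxyphenyl]-2,7-dihydroxy-8-methoxy-2,3-dihydro-4H-chromen-4-one, racemic mixture of diastereomers | COc1cc(C2C(O)Oc3c(OC)c(O)cc(OCc4ccccc4)c3C2=O)cc(OCc2ccccc2)c1OC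
A1 | alternative 1 | 5,8-dihydroxy-3-[3,4-dimethoxy-5-(propan-2-yloxy)phenyl]-7-(propan-2-yloxy)-4H-chromen-4-one | COc1cc(-c2coc3c(O)c(OC(C)C)cc(O)c3c2=O)cc(OC(C)C)c1OC
A2 | alternative 1 | racemic 1-[2,5-dihydroxy-4-(propan-2-yloxy)phenyl]-2-[3,4-dimethoxy-5-(propan-2-yloxy)phenyl]-3,3-dimethoxypropan-1-one | COC(OC)C(c1cc(OC)c(OC)c(OC(C)C)c1)C(=O)c1cc(O)c(OC(C)C)cc1O
A3 | alternative 1 | racemic 2-{2-[3,4-dimethoxy-5-(propan-2-yloxy)phenyl]-3,3-dimethoxypropanoyl}-5-(propan-2-yloxy)cyclohexa-2,5-diene-1,4-dione | COC(OC)C(c1cc(OC)c(OC)c(OC(C)C)c1)C(=O)C1=CC(=O)C(OC(C)C)=CC1=O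
A4 | alternative 2 | 5,7-bis(benzyloxy)-3-[3-(benzyloxy)-4,5-dimethoxyphenyl]-8-methoxy-4H-chromen-4-one | COc1cc(-c2coc3c(OC)c(OCc4ccccc4)cc(OCc4ccccc4)c3c2=O)cc(OCc2ccccc2)c1OC
A5 | alternative 2 | (2E)-1-[4,6-bis(benzyloxy)-2-hydroxy-3-methoxyphenyl]-3-(dimethylamino)prop-2-en-1-one | COc1c(O)c(C(=O)/C=C/N(C)C)c(OCc2ccccc2)cc1OCc1ccccc1
A6 | alternative 2 | 2-[3-(benzyloxy)-4,5-dimethoxyphenyl]-4,4,5,5-tetramethyl-1,3,2-dioxaborolane | COc1cc(B2OC(C)(C)C(C)(C)O2)cc(OCc2ccccc2)c1OC
A7 | alternative 2 | 1-[4,6-bis(benzyloxy)-2-hydroxy-3-methoxyphenyl]ethan-1-one | COc1c(O)c(C(C)=O)c(OCc2ccccc2)cc1OCc1ccccc1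
A8 | alternative 3 | racemic 5,7-bis(benzyloxy)-3-[3-(benzyloxy)-4,5-dimethoxyphenyl]-3-hydroxy-8-methoxy-2,3-dihydro-4H-chromen-4-one | COc1c(OCc2ccccc2)cc(OCc2ccccc2)c2c1OCC(O)(c1cc(OC)c(OC)c(OCc3ccccc3)c1)C2=O
A9 | alternative 3 | 4,6-bis(benzyloxy)-2-{2-[3-(benzyloxy)-4,5-dimethoxyphenyl]-2-oxoethoxy}-3-methoxybenzaldehyde | COc1c(OCc2ccccc2)cc(OCc2ccccc2)c(C=O)c1OCC(=O)c1cc(OC)c(OC)c(OCc2ccccc2)c1
A10 | alternative 3 | 4,6-bis(benzyloxy)-2-hydroxy-3-methoxybenzaldehyde | COc1c(O)c(C=O)c(OCc2ccccc2)cc1OCc1ccccc1
A11 | alternative 3 | 2-bromo-1-[3-(benzyloxy)-4,5-dimethoxyphenyl]ethan-1-one | COc1cc(C(=O)CBr)cc(OCc2ccccc2)c1OC
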